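## The problem

Flowerine (14) is a (2S)-flavanone: a chroman-4-one (ring C) fused to a ring A that carries a chelated 5-hydroxyl, a 7-methoxy group and a prenyl group at C8, with a 4-methoxyphenyl ring B on C2. C2 is the only stereocentre and has no neighbour that could direct its formation, so it must come from a chiral catalyst or reagent. It is also fragile: it sits β to the C4 ketone on a phenoxide leaving group (E1cB opening of ring C under base) and is a 4-methoxybenzylic ether (ionisation under acid). Every step after its creation must therefore stay close to neutral. Ring A raises two regiochemical questions: which of the two oxygens ortho to the acyl carbon becomes O1, and how the prenyl group reaches C8 and not C6. The prenyl olefin is acid-sensitive and would take part in any olefin metathesis, and the chelated 5-hydroxyl is a sluggish nucleophile. The enabling feature is C3, an unsubstituted CH2 between C2 and the C4 carbonyl: the C3–C4 bond can be drawn as the C3=C4 double bond of a cyclic enol silane, so ring C can be closed by metathesis between a vinyl group on C2 and the enol silane of an acetyl group on C4a. Before prenylation ring A is a symmetric 2,6-dioxygenated 4-methoxyphenyl ketone, so the O1 question disappears if the prenyl group comes last.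

## Retrosynthesis

**C8–prenyl bond.** The bond between C8 and the prenyl CH2 is cut and the five carbons are placed on O5: 14 goes back to the 5-O-prenyl ether 11, and 11 to the 5-hydroxyflavanone 9 and prenol 10. A direct C–C construction at C8 would have to tell C8 from C6 and would need base or strong acid. The oxygen-to-carbon relay uses the one free hydroxyl as anchor: the [3,3] shift from O5 can only go to C6 (C4a is blocked), and the following Cope shift carries the group to the para position, C8. Precursor 9 has no prenyl olefin, so all earlier steps are free of its acid sensitivity and of its interference with metathesis. The forward steps must alkylate a chelated phenol without base and rearrange under a Lewis acid mild enough to leave O1–C2 closed.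

**C4 carbonyl.** 9 is the hydrolysis product of the cyclic bis-silyl compound 7, with the monosilyl ketone 8 in between: the ketone is written as its enol silane and the 5-hydroxyl as its silyl ether. No skeletal bond is cut; what is gained is a C3=C4 double bond that metathesis can make. The forward reaction must put a proton on C3 without passing through a free enolate, which could expel O1.

**C3=C4 bond (ring C).** Retro-metathesis of the C3=C4 bond of 7 opens ring C to the acyclic diene 6, in which C2 carries a vinyl group and C4 is the carbon of an α-silyloxystyrene. The neighbouring cuts are weaker: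
- breaking O1–C2 would create the stereocentre in a reversible conjugate addition;
- breaking C4–C4a would need an acylation under acid on a ring with two competing positions;
- breaking C2–C3 would put a carbanion or carbene next to the labile ether.

The metathesis touches none of the bonds to C2, runs in neutral solution, and leaves a precursor with no ring beyond the two arenes and one stereocentre. The forward reaction must close onto a 1,1-disubstituted, electron-rich alkene faster than the allylic double bond can migrate.

**Silicon–oxygen bonds.** Removing both silyl groups from 6 gives the hydroxy ketone 4, by way of the aryl silyl ether 5. One reagent can do both jobs because the ketone can enolise only towards its methyl group. The forward reaction must stay basic throughout, since the benzylic allylic aryl ether of 4 ionises easily.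

**O1–C2 bond.** 4 is cut between the phenolic oxygen and the benzylic allylic carbon, giving acetophenone 3 and the linear carbonate 2, which is one acylation from alcohol 1. This is the step that creates C2: an allylic substitution that must be branched-selective and enantioselective. The two hydroxyls of 3 are equivalent, so no protecting group or regiochemical choice is needed. Cutting the aryl–oxygen bond instead would require an activated aryl halide and a preformed chiral alcohol. Compounds 1, 3 and 10 are purchasable.

## Roads not taken

**Alternative 1:** The cut is made inside ring A, between C4a and C8a, so that the aromatic ring is folded from a polyketide chain masked as pyrone A1. In the forward sense Mg(OMe)2 in methanol opens the lactone of A1 to a triketo ester enolate, the central methylene attacks the ester carbonyl (Claisen condensation), and aromatisation gives chalcone A2.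
- Merits: it copies the biosynthesis, needs no precious metal or protecting group, and delivers the whole C6–C3–C6 skeleton in one operation.
- Weak points: the ring it builds is the one part of the molecule that can be bought. A2 contains exactly the aromatic ring of 3 and is one aldol condensation away from it, so the key step solves none of the real problems. C2 would have to be set afterwards by enantioselective oxa-Michael closure of A2 to 9. That closure is reversible under the catalysis that promotes it, and chalcones of this type without an extra activating group are poor substrates. The competing aldol mode of folding is a further uncertainty.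
- Comparison: this road is better in reagent cost and in avoiding labile intermediates, and from 9 onwards both roads need the same prenylation. The chosen plan sets against it a stereocentre made irreversibly under catalyst control, never exposed to equilibrating conditions, and a purchased ring A.

**Alternative 2:** Two bonds of ring C are cut, O1–C8a and C4–C4a. This divides the target into aryne precursor A3 (fully substituted ring A, prenyl in place) and the (S)-hydroxy ester A4. With CsF, A3 releases the C4a≡C8a aryne, the alkoxide of A4 adds at C8a, and the aryl anion at C4a closes onto the ester to give flavanone A5. Its methoxymethyl group is then removed to give 14.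
- Merits: the highest convergence of the roads considered; C2 comes from A4, whose carbinol centre is available by asymmetric ketone hydrogenation, the most dependable stereocentre-forming reaction considered here; the prenyl group is present from the start, so no late rearrangement is needed. The regiochemistry is plausible, because the alkoxy group at C5 polarises the aryne so that the nucleophile enters at the distal carbon, C8a.
- Weak points: A3 is a hexasubstituted benzene (silyl, triflate, prenyl and three different oxygen functions) that needs at least as many steps as the whole chosen route. C8a is flanked by the prenyl group, which works against the electronic preference. The alkoxide of A4 can undergo retro-aldol cleavage or elimination before it meets the aryne, and secondary alkoxides are mediocre aryne traps. The prenyl olefin of a second molecule is an ene partner for the aryne.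
- Comparison: this road is better in convergence and in the reliability of the stereocentre. The chosen plan answers with a purchased, symmetric ring A that raises no regiochemical question, and with a key step of a well-known type instead of a three-event anionic cascade.

**Alternative 3:** The C2–C3 bond is cut. The precursor is α-diazo ketone A6, in which O1 already carries the 4-methoxybenzyl group that becomes C2 and ring B. A chiral dirhodium tetracarboxylate such as Rh2(PTTL)4 of the appropriate hand would decompose A6 to the carbene at C3, which inserts into the benzylic C–H bond, closing ring C and setting C2 in one step to give A7.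
- Merits: ring closure and stereocentre in the same catalytic step, and the prenyl group already at C8.
- Weak points: the carbene has easier exits than the six-membered C–H insertion. These are attack on the ether oxygen O1 followed by a [1,2]-benzyl shift, addition to the electron-rich benzyl ring, and insertion into the neighbouring 5-O-methyl group. Enantiocontrol of acceptor-only carbenes in such insertions is moderate. A7 also carries a 5-O-methyl group that must be removed selectively with a Lewis acid such as BCl3, in the presence of the prenyl olefin and the acid-sensitive C2, to reach 14.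
- Comparison: on paper this road is shorter once A6 is in hand and needs no rearrangement to place the prenyl group. The chosen plan separates the two tasks: the stereocentre goes to an allylic substitution with a strong record of enantiocontrol, the ring closure goes to a metathesis with one plausible outcome, and the free 5-hydroxyl is reached without dealkylation.

Key step: step 4

Assumption: the (Sa,Sc,Sc) phosphoramidite is taken to give the S ether, in line with the (Ra,Rc,Rc) ligand giving R-configured branched products from cinnamyl carbonates and heteroatom nucleophiles; if the sense is the reverse, only the ligand enantiomer is exchanged.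

## Route

Step 1
Reactants: 1 (E)-4-methoxycinnamyl alcohol
Product: 2 (E)-3-(4-methoxyphenyl)allyl methyl carbonate
Conditions: ClCO2Me, pyridine, CH2Cl2, 0 °C
Reagents that add atoms: methyl chloroformate, COC(=O)Cl
Why: Acylation of the primary allylic alcohol by a chloroformate with pyridine as base (carbonate formation); the E alkene is untouched, and the product is kept cold and used soon because electron-rich cinnamyl carbonates ionise easily.

Step 2
Reactants: 2 (E)-3-(4-methoxyphenyl)allyl methyl carbonate; 3 2',6'-dihydroxy-4'-methoxyacetophenone
Product: 4 1-(2-hydroxy-4-methoxy-6-{[(1S)-1-(4-methoxyphenyl)prop-2-en-1-yl]oxy}phenyl)ethan-1-one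
Conditions: [Ir(cod)Cl]2 (2 mol%), (Sa,Sc,Sc)-(1,1'-binaphthalene-2,2'-diyl) N,N-bis(1-phenylethyl)phosphoramidite (4 mol%), n-PrNH2 pre-activation; 3 (1.5 equiv), LiOt-Bu (1.2 equiv), THF, rt
Reagents that add atoms: none
Why: Iridium-catalysed asymmetric allylic etherification: the cyclometalated iridium–phosphoramidite complex ionises 2 to a (4-methoxyphenyl)allyl complex and the lithium monoaryloxide of 3 attacks the aryl-substituted terminus from the face opposite the metal, giving the branched ether and setting C2 as S under ligand control. Because 3 is symmetric either oxygen gives the same product, and the remaining hydroxyl of 4, held in a hydrogen bond to the acetyl group and left undeprotonated, should not react a second time.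

Step 3
Reactants: 4 1-(2-hydroxy-4-methoxy-6-{[(1S)-1-(4-methoxyphenyl)prop-2-en-1-yl]oxy}phenyl)ethan-1-one
Product: 6 tert-butyl{[1-(2-[(tert-butyldimethylsilyl)oxy]-4-methoxy-6-{[(1S)-1-(4-methoxyphenyl)prop-2-en-1-yl]oxy}phenyl)ethenyl]oxy}dimethylsilane, via aryl silyl ether ketone 5 (not isolated)
Conditions: TBSOTf (2.5 equiv), Et3N (4 equiv), CH2Cl2, −78 → 0 °C
Reagents that add atoms: tert-butyldimethylsilyl trifluoromethanesulfonate (TBSOTf), CC(C)(C)[Si](C)(C)OS(=O)(=O)C(F)(F)F
Why: Silyl triflate/amine silylation: the phenol is capped first (5) and the methyl ketone, which can enolise only towards CH3, is then converted into its enol silane by soft enolisation. Excess Et3N keeps the medium basic so that the ionisable benzylic allylic ether does not meet free silyl triflate or triflic acid.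

Step 4
Reactants: 6 tert-butyl{[1-(2-[(tert-butyldimethylsilyl)oxy]-4-methoxy-6-{[(1S)-1-(4-methoxyphenyl)prop-2-en-1-yl]oxy}phenyl)ethenyl]oxy}dimethylsilane
Product: 7 (2S)-4,5-bis[(tert-butyldimethylsilyl)oxy]-7-methoxy-2-(4-methoxyphenyl)-2H-chromene
Conditions: (H2IMes)(PCy3)Cl2Ru=CHPh (second-generation Grubbs catalyst, 5–10 mol%), 1,4-benzoquinone (20 mol%), degassed toluene (0.01 M), 50 °C, argon sparge, dark
Reagents that add atoms: none
Why: The active ruthenium species from (H2IMes)(PCy3)Cl2Ru=CHPh first exchanges onto the unhindered monosubstituted vinyl group, placing the carbene on the carbon that becomes C3; the enol silane, being 1,1-disubstituted, electron-rich and flanked by a 2,6-disubstituted arene, is not a site of initiation. Intramolecular [2+2] addition of this carbene to the enol-silane C=CH2 with ruthenium on the terminal CH2 gives a ruthenacyclobutane, and cycloreversion releases ring C with the C3=C4 bond and Ru=CH2, which re-enters at the vinyl group of the next molecule with loss of ethylene. The closest known reaction types are ring-closing metathesis of silyl enol ethers with terminal alkenes to cyclic enol silanes and of 2-vinylaryl allyl ethers to 2H-chromenes with the same catalyst. Ring C is closed as a six-membered ring by the metathesis itself, with both alkene carbons (C3 and C4) becoming ring members. No stereocentre is made; C2 keeps the S configuration from step 2 because no bond to it is broken. The step needs ring closure to outrun ruthenium hydride migration of the allylic double bond into conjugation with O1 and ring B, which would erase C2: benzoquinone scavenges the hydride, dilution and sparging remove ethylene, and 50 °C in the dark should keep Claisen rearrangement of the aryl allyl ether and electrocyclic opening of the 2H-chromene out of reach. Intermolecular metathesis is disfavoured because the only reactive alkene is a hindered secondary allylic one and the enol silane does not homodimerise.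

Step 5
Reactants: 7 (2S)-4,5-bis[(tert-butyldimethylsilyl)oxy]-7-methoxy-2-(4-methoxyphenyl)-2H-chromene
Product: 9 (2S)-5-hydroxy-7-methoxy-2-(4-methoxyphenyl)chroman-4-one, via 5-silyloxyflavanone 8 (not isolated)
Conditions: HF·pyridine, pyridine, THF, 0 °C → rt
Reagents that add atoms: none
Why: Acid-mediated protodesilylation: the electron-rich enol silane is protonated at C3 and loses silicon to fluoride to give ketone 8, after which the aryl silyl ether peri to the carbonyl is cleaved by HF. No free enolate is formed and pyridine buffers the medium, so C2, which the protonation does not touch, should keep its configuration.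

Step 6
Reactants: 9 (2S)-5-hydroxy-7-methoxy-2-(4-methoxyphenyl)chroman-4-one; 10 3-methylbut-2-en-1-ol
Product: 11 (2S)-7-methoxy-2-(4-methoxyphenyl)-5-[(3-methylbut-2-en-1-yl)oxy]chroman-4-one
Conditions: PPh3, DIAD, THF, 0 °C → rt
Reagents that add atoms: none
Why: Mitsunobu etherification of the chelated 5-hydroxyl with a primary allylic alcohol; it avoids the carbonate or hydride bases that would open ring C by β-elimination, and substitution at the primary carbon gives the unrearranged prenyl ether.

Step 7
Reactants: 11 (2S)-7-methoxy-2-(4-methoxyphenyl)-5-[(3-methylbut-2-en-1-yl)oxy]chroman-4-one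
Product: 14 Flowerine, (2S)-5-hydroxy-7-methoxy-2-(4-methoxyphenyl)-8-(3-methylbut-2-en-1-yl)chroman-4-one, via C6 ortho-dienone 12 (not isolated), via C8 para-dienone 13 (not isolated)
Conditions: Eu(fod)3 (10 mol%), CHCl3, 60 °C, sealed tube
Reagents that add atoms: none
Why: Eu(fod)3-catalysed domino Claisen–Cope (para-Claisen) rearrangement: chelation of europium between the C4 carbonyl and O5 triggers the [3,3] shift of the prenyl group to C6 with inversion of the allyl unit (12), a second [3,3] shift moves it to C8 and restores the prenyl connectivity (13), and enolisation gives the chelated phenol 14. C4a is blocked and C2 is remote, so the configuration should be unchanged.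

## Compound list

1 | (E)-4-methoxycinnamyl alcohol | COc1ccc(/C=C/CO)cc1 | starting material
2 | (E)-3-(4-methoxyphenyl)allyl methyl carbonate | COC(=O)OC/C=C/c1ccc(OC)cc1 | intermediate
3 | 2',6'-dihydroxy-4'-methoxyacetophenone | CC(=O)c1c(O)cc(OC)cc1O | starting material
4 | 1-(2-hydroxy-4-methoxy-6-{[(1S)-1-(4-methoxyphenyl)prop-2-en-1-yl]oxy}phenyl)ethan-1-one | COc1ccc([C@@H](Oc2cc(OC)cc(O)c2C(C)=O)C=C)cc1 | intermediate
5 | 1-(2-[(tert-butyldimethylsilyl)oxy]-4-methoxy-6-{[(1S)-1-(4-methoxyphenyl)prop-2-en-1-yl]oxy}phenyl)ethan-1-one | COc1ccc([C@@H](Oc2cc(OC)cc(O[Si](C)(C)C(C)(C)C)c2C(C)=O)C=C)cc1 | intermediate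
6 | tert-butyl{[1-(2-[(tert-butyldimethylsilyl)oxy]-4-methoxy-6-{[(1S)-1-(4-methoxyphenyl)prop-2-en-1-yl]oxy}phenyl)ethenyl]oxy}dimethylsilane | COc1ccc([C@@H](Oc2cc(OC)cc(O[Si](C)(C)C(C)(C)C)c2C(=C)O[Si](C)(C)C(C)(C)C)C=C)cc1 | intermediate
7 | (2S)-4,5-bis[(tert-butyldimethylsilyl)oxy]-7-methoxy-2-(4-methoxyphenyl)-2H-chromene | COc1ccc([C@@H]2C=C(O[Si](C)(C)C(C)(C)C)c3c(O[Si](C)(C)C(C)(C)C)cc(OC)cc3O2)cc1 | intermediate
8 | (2S)-5-[(tert-butyldimethylsilyl)oxy]-7-methoxy-2-(4-methoxyphenyl)chroman-4-one | COc1ccc([C@@H]2CC(=O)c3c(O[Si](C)(C)C(C)(C)C)cc(OC)cc3O2)cc1 | intermediate
9 | (2S)-5-hydroxy-7-methoxy-2-(4-methoxyphenyl)chroman-4-one | COc1ccc([C@@H]2CC(=O)c3c(O)cc(OC)cc3O2)cc1 | intermediate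
10 | 3-methylbut-2-en-1-ol | CC(C)=CCO | starting material
11 | (2S)-7-methoxy-2-(4-methoxyphenyl)-5-[(3-methylbut-2-en-1-yl)oxy]chroman-4-one | COc1ccc([C@@H]2CC(=O)c3c(OCC=C(C)C)cc(OC)cc3O2)cc1 | intermediate
12 | (2S)-7-methoxy-2-(4-methoxyphenyl)-6-(2-methylbut-3-en-2-yl)-2,3-dihydro-4H-chromene-4,5(6H)-dione (either C6 epimer) | COc1ccc([C@@H]2CC(=O)C3=C(O2)C=C(OC)C(C(C)(C)C=C)C3=O)cc1 | intermediate
13 | (2S)-7-methoxy-2-(4-methoxyphenyl)-8-(3-methylbut-2-en-1-yl)-2,3-dihydro-4H-chromene-4,5(8H)-dione (either C8 epimer) | COc1ccc([C@@H]2CC(=O)C3=C(O2)C(CC=C(C)C)C(OC)=CC3=O)cc1 | intermediate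
14 | Flowerine, (2S)-5-hydroxy-7-methoxy-2-(4-methoxyphenyl)-8-(3-methylbut-2-en-1-yl)chroman-4-one | COc1ccc([C@@H]2CC(=O)c3c(O)cc(OC)c(CC=C(C)C)c3O2)cc1 | target

## Step count and least certain steps

Total step count: 7. Longest linear sequence: 7 steps (1 → 14).

**Step 4 (key step).** The most likely failure is slow closure of the ruthenium carbene onto the hindered, electron-rich 1,1-disubstituted enol silane, which lies next to the silyloxy group on the arene. That leaves time for ruthenium hydride migration of the allylic double bond (loss of C2) and for catalyst deactivation as a heteroatom-stabilised carbene. Fallback: the C4 oxygen is taken out of the metathesis and introduced afterwards.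
- Setting out from 4, the phenol alone is silylated (TBSCl, imidazole, DMF) so that 5 is isolated.
- Reduction with i-Bu2AlH at −78 °C gives 1-(2-[(tert-butyldimethylsilyl)oxy]-4-methoxy-6-{[(1S)-1-(4-methoxyphenyl)prop-2-en-1-yl]oxy}phenyl)ethan-1-ol F1 (both carbinol epimers).
- Burgess dehydration gives the styrene tert-butyl(3-methoxy-5-{[(1S)-1-(4-methoxyphenyl)prop-2-en-1-yl]oxy}-2-vinylphenoxy)dimethylsilane F2.
- Ring-closing metathesis of F2 with the same ruthenium catalyst, now between two monosubstituted alkenes, should give (2S)-5-[(tert-butyldimethylsilyl)oxy]-7-methoxy-2-(4-methoxyphenyl)-2H-chromene F3.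
- Mukaiyama hydration (Mn(dpm)3, PhSiH3, O2, i-PrOH) places the hydroxyl at the benzylic C4, giving (2S)-5-[(tert-butyldimethylsilyl)oxy]-7-methoxy-2-(4-methoxyphenyl)chroman-4-ol F4 (both C4 epimers).
- Dess–Martin oxidation returns to the route at 8, which the conditions of step 5 take on to 9.

**Step 2.** The aryloxide of 3 is chelated, hindered and a good leaving group, and the 4-methoxyphenyl group stabilises the allyl cation. The likely failure is therefore re-ionisation of the product by the catalyst, with erosion of enantiomeric purity and drift to the linear ether or to C-allylation of the electron-rich ring. Fallback: the stereocentre is made first and transferred stereospecifically, setting out from 3.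
- Racemic 1-(4-methoxyphenyl)prop-2-en-1-ol F5 is made from 4-methoxybenzaldehyde and CH2=CHMgBr.
- Kinetic resolution by acylation with Candida antarctica lipase B and vinyl acetate leaves (S)-1-(4-methoxyphenyl)prop-2-en-1-ol F6.
- n-BuLi and Boc2O convert it into tert-butyl [(1S)-1-(4-methoxyphenyl)prop-2-en-1-yl] carbonate F7.
- RhCl(PPh3)3/P(OMe)3-catalysed allylic etherification with the sodium aryloxide of 3 (from NaN(SiMe3)2), which proceeds with net retention at the branched position, returns to the route at 4.

**Step 3.** The likely failure is Lewis-acid-induced ionisation of the benzylic allylic aryl ether by the silyl triflate (racemisation or allyl migration), or incomplete enolisation of the twisted ketone. Fallback: the two silylations are separated and the enol silane is made by base instead of by electrophilic activation. Setting out from 4, TBSCl and imidazole in DMF give 5 as an isolated compound. Its ketone is deprotonated with KN(SiMe3)2 in THF at −78 °C and the potassium enolate is trapped on oxygen with TBSCl, which returns to the route at 6 (no new compound, F0).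

**Step 7.** The likely failures are arrest of the relay at C6, by enolisation of dienone 12 before the Cope shift, and Lewis-acid-promoted opening of the O1–C2 bond with loss of enantiomeric purity. Fallback: the prenyl group is attached by cross-coupling, setting out from 7.
- Brief treatment with dilute aqueous HCl in THF at 0 °C hydrolyses only the enol silane, so that 8 is isolated.
- NIS in MeCN should iodinate C8, because the bulky silyl ether on O5 shields C6, giving (2S)-5-[(tert-butyldimethylsilyl)oxy]-8-iodo-7-methoxy-2-(4-methoxyphenyl)chroman-4-one F8.
- Stille coupling with Bu3SnCH2CH=CMe2 and Pd(PPh3)4 in DMF at 80 °C, under neutral conditions, gives (2S)-5-[(tert-butyldimethylsilyl)oxy]-7-methoxy-2-(4-methoxyphenyl)-8-(3-methylbut-2-en-1-yl)chroman-4-one F9.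
- HF·pyridine removes the silyl group and returns to the route at 14.

## Further compounds

F1 | step 4 | 1-(2-[(tert-butyldimethylsilyl)oxy]-4-methoxy-6-{[(1S)-1-(4-methoxyphenyl)prop-2-en-1-yl]oxy}phenyl)ethan-1-ol | COc1ccc([C@@H](Oc2cc(OC)cc(O[Si](C)(C)C(C)(C)C)c2C(C)O)C=C)cc1
F2 | step 4 | tert-butyl(3-methoxy-5-{[(1S)-1-(4-methoxyphenyl)prop-2-en-1-yl]oxy}-2-vinylphenoxy)dimethylsilane | COc1ccc([C@@H](Oc2cc(OC)cc(O[Si](C)(C)C(C)(C)C)c2C=C)C=C)cc1
F3 | step 4 | (2S)-5-[(tert-butyldimethylsilyl)oxy]-7-methoxy-2-(4-methoxyphenyl)-2H-chromene | COc1ccc([C@@H]2C=Cc3c(O[Si](C)(C)C(C)(C)C)cc(OC)cc3O2)cc1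
F4 | step 4 | (2S)-5-[(tert-butyldimethylsilyl)oxy]-7-methoxy-2-(4-methoxyphenyl)chroman-4-ol | COc1ccc([C@@H]2CC(O)c3c(O[Si](C)(C)C(C)(C)C)cc(OC)cc3O2)cc1
F5 | step 2 | 1-(4-methoxyphenyl)prop-2-en-1-ol (racemic) | COc1ccc(C(O)C=C)cc1
F6 | step 2 | (S)-1-(4-methoxyphenyl)prop-2-en-1-ol | COc1ccc([C@@H](O)C=C)cc1
F7 | step 2 | tert-butyl [(1S)-1-(4-methoxyphenyl)prop-2-en-1-yl] carbonate | COc1ccc([C@@H](OC(=O)OC(C)(C)C)C=C)cc1
F0 | step 3 | none | none
F8 | step 7 | (2S)-5-[(tert-butyldimethylsilyl)oxy]-8-iodo-7-methoxy-2-(4-methoxyphenyl)chroman-4-one | COc1ccc([C@@H]2CC(=O)c3c(O[Si](C)(C)C(C)(C)C)cc(OC)c(I)c3O2)cc1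
F9 | step 7 | (2S)-5-[(tert-butyldimethylsilyl)oxy]-7-methoxy-2-(4-methoxyphenyl)-8-(3-methylbut-2-en-1-yl)chroman-4-one | COc1ccc([C@@H]2CC(=O)c3c(O[Si](C)(C)C(C)(C)C)cc(OC)c(CC=C(C)C)c3O2)cc1
A1 | alternative 1 | 4-methoxy-6-[(E)-4-(4-methoxyphenyl)-2-oxobut-3-en-1-yl]-2H-pyran-2-one | COc1ccc(/C=C/C(=O)CC2=CC(OC)=CC(=O)O2)cc1
A2 | alternative 1 | (E)-1-(2,6-dihydroxy-4-methoxyphenyl)-3-(4-methoxyphenyl)prop-2-en-1-one | COc1ccc(/C=C/C(=O)c2c(O)cc(OC)cc2O)cc1
A3 | alternative 2 | 3-methoxy-5-(methoxymethoxy)-2-(3-methylbut-2-en-1-yl)-6-(trimethylsilyl)phenyl trifluoromethanesulfonate | COCOc1cc(OC)c(CC=C(C)C)c(OS(=O)(=O)C(F)(F)F)c1[Si](C)(C)C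
A4 | alternative 2 | methyl (S)-3-hydroxy-3-(4-methoxyphenyl)propanoate | COc1ccc([C@@H](O)CC(=O)OC)cc1
A5 | alternative 2 | (S)-7-methoxy-5-(methoxymethoxy)-2-(4-methoxyphenyl)-8-(3-methylbut-2-en-1-yl)chroman-4-one | COc1ccc([C@@H]2CC(=O)c3c(OCOC)cc(OC)c(CC=C(C)C)c3O2)cc1
A6 | alternative 3 | 2-diazo-1-{4,6-dimethoxy-2-[(4-methoxybenzyl)oxy]-3-(3-methylbut-2-en-1-yl)phenyl}ethan-1-one | COc1ccc(COc2c(CC=C(C)C)c(OC)cc(OC)c2C(=O)C=[N+]=[N-])cc1
A7 | alternative 3 | (S)-5,7-dimethoxy-2-(4-methoxyphenyl)-8-(3-methylbut-2-en-1-yl)chroman-4-one | COc1ccc([C@@H]2CC(=O)c3c(OC)cc(OC)c(CC=C(C)C)c3O2)cc1
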